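## Plan

- **Cuts:** the three O-protecting-group bonds; C8–CMe2 of the 1,1-dimethylallyl group (back to a 7-O-prenyl ether); C7–O and C5–O (back to C–F); then O1–C8a and C2–C3 of ring C together, which separates an A-ring ketone from a B-ring acyl donor. In the B fragment: the C2′–prenyl bond and the pyran ring of the chroman.
- **Enabling feature:** ring A carries its oxygens at C5, C7 and C8a in a 1,3,5 array around C4a, which bears the C4 carbonyl. This is the pattern of a mono-acylated 1,3,5-trifluorobenzene, so the C4 carbonyl activates C8a–F for closure of ring C and then C5–F (ortho, peri) and C7–F (para) for ether formation.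
- **Forward order:** ketone 6 (steps 1–3); chroman ring of the B fragment (steps 4–6), then prenyl group and acyl imidazolide (steps 7–12); ring C closes last (step 13); then C5–O, C7–O, O7→C8 allyl shift and deprotection (steps 14–17).
- **Stereochemistry:** none to set; every selectivity issue is regiochemical.

Key step: step 13

Remark: the target SMILES contains no stereocentre and no stereogenic double bond, so the compound is achiral and "single enantiomer" requires no stereocontrol.
Abbreviation: Chr = 8-(methoxymethoxy)-2,2-dimethyl-5-(3-methylbut-2-en-1-yl)chroman-6-yl.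

## Route

Step 1
Reactants: 1 methyl glycolate
Product: 2 methyl 2-(methoxymethoxy)acetate
Conditions: MOMCl, i-Pr2NEt, CH2Cl2, 0 °C → rt
Reagents that add atoms: chloromethyl methyl ether (MOMCl), COCCl
Why: O-alkylation of the primary alcohol by the α-chloro ether under amine base (standard MOM acetal formation) should leave the ester untouched.

Step 2
Reactants: 2 methyl 2-(methoxymethoxy)acetate
Product: 3 N-methoxy-2-(methoxymethoxy)-N-methylacetamide
Conditions: MeNH(OMe)·HCl, i-PrMgCl, THF, −20 → 0 °C
Reagents that add atoms: N,O-dimethylhydroxylamine hydrochloride, CNOC.Cl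
Why: Weinreb amide formation by aminolysis of the ester with the magnesium amide generated in the flask is a standard, clean conversion of unhindered esters.

Step 3
Reactants: 4 1,3,5-trifluorobenzene; 3 N-methoxy-2-(methoxymethoxy)-N-methylacetamide
Product: 6 2-(methoxymethoxy)-1-(2,4,6-trifluorophenyl)ethan-1-one, via 2,4,6-trifluorophenyllithium 5 (not isolated)
Conditions: n-BuLi, THF, −78 °C; then 3, −78 °C; cold aq. NH4Cl
Reagents that add atoms: none
Why: deprotonation between two fluorines (all three C–H are equivalent) followed by Weinreb ketone synthesis should stop at the ketone because the chelated tetrahedral adduct persists until the quench, and −78 °C prevents aryne formation by LiF loss.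

Step 4
Reactants: 7 6-bromovanillin (2-bromo-4-hydroxy-5-methoxybenzaldehyde); 8 3-chloro-3-methylbut-1-yne
Product: 9 2-bromo-5-methoxy-4-[(2-methylbut-3-yn-2-yl)oxy]benzaldehyde
Conditions: K2CO3, KI, CuI (cat.), acetone, reflux
Reagents that add atoms: none
Why: copper-assisted O-alkylation of the single phenoxide with the tertiary propargylic chloride is the standard entry to aryl 1,1-dimethylpropargyl ethers, also for electron-poor phenols.

Step 5
Reactants: 9 2-bromo-5-methoxy-4-[(2-methylbut-3-yn-2-yl)oxy]benzaldehyde
Product: 11 5-bromo-8-methoxy-2,2-dimethyl-2H-chromene-6-carbaldehyde, via allenylphenol 10 (not isolated)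
Conditions: PhNEt2, 180 °C
Reagents that add atoms: none
Why: the aryl propargyl ether Claisen rearrangement can only end productively at the one free ortho position (the other carries OMe), and 1,5-hydrogen shift with oxa-6π electrocyclisation of the allenylphenol should give the 2,2-dimethylchromene.

Step 6
Reactants: 11 5-bromo-8-methoxy-2,2-dimethyl-2H-chromene-6-carbaldehyde
Product: 12 5-bromo-8-methoxy-2,2-dimethylchromane-6-carbaldehyde
Conditions: H2 (1–3 atm), RhCl(PPh3)3 (cat.), PhH/EtOH, rt
Reagents that add atoms: none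
Why: homogeneous hydrogenation of the cis-disubstituted styrenic double bond with Wilkinson's catalyst should spare the aryl bromide (which Pd/C would cleave) and, at room temperature, the aldehyde.

Step 7
Reactants: 12 5-bromo-8-methoxy-2,2-dimethylchromane-6-carbaldehyde
Product: 13 5-bromo-6-(dimethoxymethyl)-8-methoxy-2,2-dimethylchromane
Conditions: HC(OMe)3, MeOH, p-TsOH (cat.), rt
Reagents that add atoms: trimethyl orthoformate, COC(OC)OC; methanol, CO
Why: acid-catalysed acetalisation driven by the orthoformate as water scavenger masks the aldehyde for the organolithium step.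

Step 8
Reactants: 13 5-bromo-6-(dimethoxymethyl)-8-methoxy-2,2-dimethylchromane; 14 1-bromo-3-methylbut-2-ene (prenyl bromide)
Product: 17 8-methoxy-2,2-dimethyl-5-(3-methylbut-2-en-1-yl)chromane-6-carbaldehyde, via aryllithium 15 (not isolated), via prenylated dimethyl acetal 16 (not isolated)
Conditions: n-BuLi, THF, −78 °C; CuBr·SMe2 (10 mol %), 14, −78 → 0 °C; then 1 M HCl, THF, rt
Reagents that add atoms: water, O
Why: bromine–lithium exchange (aryllithium held by the ortho acetal oxygen) and copper-catalysed SN2 allylation at the CH2 terminus of prenyl bromide should give the linear prenyl arene, since SN2′ attack would place a quaternary carbon on a di-ortho-substituted ring, and the dimethyl acetal hydrolyses in the acidic work-up.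

Step 9
Reactants: 17 8-methoxy-2,2-dimethyl-5-(3-methylbut-2-en-1-yl)chromane-6-carbaldehyde
Product: 18 8-hydroxy-2,2-dimethyl-5-(3-methylbut-2-en-1-yl)chromane-6-carbaldehyde
Conditions: NaSEt, DMF, 120 °C (Ar); then aq. HCl
Reagents that add atoms: none
Why: SN2 demethylation by thiolate attacks only the methyl ether, because the chroman ether carbon is tertiary, and the weakly basic thiolate should tolerate the aldehyde and the prenyl group.

Step 10
Reactants: 18 8-hydroxy-2,2-dimethyl-5-(3-methylbut-2-en-1-yl)chromane-6-carbaldehyde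
Product: 19 8-(methoxymethoxy)-2,2-dimethyl-5-(3-methylbut-2-en-1-yl)chromane-6-carbaldehyde
Conditions: MOMCl, i-Pr2NEt, CH2Cl2, 0 °C → rt
Reagents that add atoms: chloromethyl methyl ether (MOMCl), COCCl
Why: MOM protection of the only phenol gives an ether that survives base, organolithium amides and heat and is removed by acid at the end.

Step 11
Reactants: 19 8-(methoxymethoxy)-2,2-dimethyl-5-(3-methylbut-2-en-1-yl)chromane-6-carbaldehyde
Product: 20 8-(methoxymethoxy)-2,2-dimethyl-5-(3-methylbut-2-en-1-yl)chromane-6-carboxylic acid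
Conditions: NaClO2, NaH2PO4, 2-methylbut-2-ene (excess), t-BuOH/H2O, 0 °C → rt
Reagents that add atoms: sodium chlorite, [Na+].[O-]Cl=O
Why: Pinnick oxidation at buffered pH should leave the MOM ether intact, and the excess 2-methylbut-2-ene scavenges hypochlorous acid before it can chlorinate the prenyl alkene or the electron-rich ring.

Step 12
Reactants: 20 8-(methoxymethoxy)-2,2-dimethyl-5-(3-methylbut-2-en-1-yl)chromane-6-carboxylic acid
Product: 21 Chr–C(=O)–imidazol-1-yl (the 1-acylimidazole of acid 20)
Conditions: CDI, CH2Cl2, rt; rapid cold-water wash, dry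
Reagents that add atoms: 1,1′-carbonyldiimidazole (CDI), O=C(n1ccnc1)n1ccnc1
Why: activation of the acid as the acyl imidazolide with loss of CO2 is neutral and MOM-compatible, and the wash removes the co-formed imidazole, which would otherwise protonate the enolate in step 13.

Step 13
Reactants: 6 2-(methoxymethoxy)-1-(2,4,6-trifluorophenyl)ethan-1-one; 21 Chr–C(=O)–imidazol-1-yl
Product: 24 5,7-difluoro-3-(methoxymethoxy)-2-Chr-4H-chromen-4-one, via lithium enolate 22 (not isolated), via 2-alkoxy-1,3-diketone 23 (not isolated)
Conditions: LiHMDS (2.0 equiv), THF, −78 °C; 21, −78 → 0 °C; then 50 °C; aq. NH4Cl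
Reagents that add atoms: none
Why: LiHMDS turns 6 into the chelated lithium enolate 22, whose carbon attacks the acyl imidazolide in a crossed Claisen condensation (C2–C3), and the second equivalent of base converts the resulting 2-alkoxy-1,3-diketone 23 into its enolate. On warming, the enolate oxygen on the B-ring side adds to an ortho C–F carbon of the trifluorophenyl ring, which the adjacent C4 carbonyl and the two other fluorines activate, and fluoride loss from the Meisenheimer adduct forms O1–C8a. The closest known reaction type is chromone and flavone synthesis from 2-fluoroaryl ketones by 1,3-diketone formation and intramolecular SNAr. Ring C closes by a six-membered addition–elimination at an aromatic carbon (6-exo-trig with respect to the ring C=C bond), and no stereocentre is formed. C- over O-acylation should be secured by pairing a lithium enolate with an acyl imidazolide in THF, and the two ortho fluorines are equivalent, so only one chromone can arise. The six-membered closure should outrun intermolecular attack at the para fluorine because no free amide base remains after 2.0 equiv and the temperature stays at or below 50 °C.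

Step 14
Reactants: 24 5,7-difluoro-3-(methoxymethoxy)-2-Chr-4H-chromen-4-one
Product: 25 7-fluoro-3-(methoxymethoxy)-2-Chr-5-[2-(trimethylsilyl)ethoxy]-4H-chromen-4-one
Conditions: Me3SiCH2CH2OH (1.05 equiv), NaH, THF, −20 → 0 °C
Reagents that add atoms: 2-(trimethylsilyl)ethanol, C[Si](C)(C)CCO
Why: in a weakly ion-separating solvent the sodium alkoxide bound to the C4 carbonyl oxygen should be delivered to the peri C5–F through a six-membered chelate (ortho-directed SNAr, as with alkoxides on 2,4-difluoroaryl ketones and 5,7-difluoroquinazolinones), and one equivalent at low temperature should avoid the slower second substitution.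

Step 15
Reactants: 25 7-fluoro-3-(methoxymethoxy)-2-Chr-5-[2-(trimethylsilyl)ethoxy]-4H-chromen-4-one; 26 3-methylbut-2-en-1-ol
Product: 28 3-(methoxymethoxy)-2-Chr-7-[(3-methylbut-2-en-1-yl)oxy]-5-[2-(trimethylsilyl)ethoxy]-4H-chromen-4-one, via sodium prenyloxide 27 (not isolated)
Conditions: NaH, THF/DMF (4:1), 0 → 50 °C
Reagents that add atoms: none
Why: SNAr at the one remaining C–F, para to the carbon that bears the C4 carbonyl, has no regiochemical alternative, the MOM and silylethyl ethers are inert to alkoxide, and the sodium fluoride formed is insoluble and should not attack silicon.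

Step 16
Reactants: 28 3-(methoxymethoxy)-2-Chr-7-[(3-methylbut-2-en-1-yl)oxy]-5-[2-(trimethylsilyl)ethoxy]-4H-chromen-4-one
Product: 30 7-hydroxy-3-(methoxymethoxy)-2-Chr-8-(2-methylbut-3-en-2-yl)-5-[2-(trimethylsilyl)ethoxy]-4H-chromen-4-one, via cyclohexadienone 29 (not isolated)
Conditions: PhNEt2, 200 °C (sealed tube or microwave, Ar)
Reagents that add atoms: none
Why: the aromatic Claisen rearrangement ([3,3], allyl inversion) turns the O-prenyl group into the C-bound 1,1-dimethylallyl group, and it should go to C8 because the C7–C8 bond of a chromone has the higher double-bond character (7-allyloxychromones and -coumarins rearrange to C8), the C5 oxygen is not hydrogen-bonded to C4=O, and the bulky C5 ether shields C6.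

Step 17
Reactants: 30 7-hydroxy-3-(methoxymethoxy)-2-Chr-8-(2-methylbut-3-en-2-yl)-5-[2-(trimethylsilyl)ethoxy]-4H-chromen-4-one
Product: 32 broussoflavonol E, via 5,7-dihydroxy bis-MOM ether 31 (not isolated)
Conditions: TBAF, THF, 50 °C; then MeOH, 3 M aq. HCl, 40 °C
Reagents that add atoms: none
Why: fluoride attack at silicon with β-elimination releases ethylene and the carbonyl-stabilised C5 phenoxide, and acid-catalysed acetal methanolysis then removes both MOM groups under conditions that should be too mild to protonate the vinyl or prenyl double bonds.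

## Compound list

1 | methyl glycolate | COC(=O)CO | starting material
2 | methyl 2-(methoxymethoxy)acetate | COCOCC(=O)OC | intermediate
3 | N-methoxy-2-(methoxymethoxy)-N-methylacetamide | COCOCC(=O)N(C)OC | intermediate
4 | 1,3,5-trifluorobenzene | Fc1cc(F)cc(F)c1 | starting material
5 | 2,4,6-trifluorophenyllithium (formed in the flask) | [Li]c1c(F)cc(F)cc1F | intermediate
6 | 2-(methoxymethoxy)-1-(2,4,6-trifluorophenyl)ethan-1-one | COCOCC(=O)c1c(F)cc(F)cc1F | intermediate
7 | 6-bromovanillin (2-bromo-4-hydroxy-5-methoxybenzaldehyde) | COc1cc(C=O)c(Br)cc1O | starting material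
8 | 3-chloro-3-methylbut-1-yne | C#CC(C)(C)Cl | starting material
9 | 2-bromo-5-methoxy-4-[(2-methylbut-3-yn-2-yl)oxy]benzaldehyde | COc1cc(C=O)c(Br)cc1OC(C)(C)C#C | intermediate
10 | 2-bromo-4-hydroxy-5-methoxy-3-(3-methylbuta-1,2-dien-1-yl)benzaldehyde (allenylphenol, formed in the flask) | COc1cc(C=O)c(Br)c(C=C=C(C)C)c1O | intermediate
11 | 5-bromo-8-methoxy-2,2-dimethyl-2H-chromene-6-carbaldehyde | COc1cc(C=O)c(Br)c2C=CC(C)(C)Oc12 | intermediate
12 | 5-bromo-8-methoxy-2,2-dimethylchromane-6-carbaldehyde | COc1cc(C=O)c(Br)c2CCC(C)(C)Oc12 | intermediate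
13 | 5-bromo-6-(dimethoxymethyl)-8-methoxy-2,2-dimethylchromane | COc1cc(C(OC)OC)c(Br)c2CCC(C)(C)Oc12 | intermediate
14 | 1-bromo-3-methylbut-2-ene (prenyl bromide) | CC(C)=CCBr | starting material
15 | [6-(dimethoxymethyl)-8-methoxy-2,2-dimethylchroman-5-yl]lithium (formed in the flask) | [Li]c1c(C(OC)OC)cc(OC)c2OC(C)(C)CCc12 | intermediate
16 | 6-(dimethoxymethyl)-8-methoxy-2,2-dimethyl-5-(3-methylbut-2-en-1-yl)chromane (formed in the flask) | COc1cc(C(OC)OC)c(CC=C(C)C)c2CCC(C)(C)Oc12 | intermediate
17 | 8-methoxy-2,2-dimethyl-5-(3-methylbut-2-en-1-yl)chromane-6-carbaldehyde | COc1cc(C=O)c(CC=C(C)C)c2CCC(C)(C)Oc12 | intermediate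
18 | 8-hydroxy-2,2-dimethyl-5-(3-methylbut-2-en-1-yl)chromane-6-carbaldehyde | Oc1cc(C=O)c(CC=C(C)C)c2CCC(C)(C)Oc12 | intermediate
19 | 8-(methoxymethoxy)-2,2-dimethyl-5-(3-methylbut-2-en-1-yl)chromane-6-carbaldehyde | COCOc1cc(C=O)c(CC=C(C)C)c2CCC(C)(C)Oc12 | intermediate
20 | 8-(methoxymethoxy)-2,2-dimethyl-5-(3-methylbut-2-en-1-yl)chromane-6-carboxylic acid | COCOc1cc(C(=O)O)c(CC=C(C)C)c2CCC(C)(C)Oc12 | intermediate
21 | (1H-imidazol-1-yl)[8-(methoxymethoxy)-2,2-dimethyl-5-(3-methylbut-2-en-1-yl)chroman-6-yl]methanone | COCOc1cc(C(=O)n3ccnc3)c(CC=C(C)C)c2CCC(C)(C)Oc12 | intermediate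
22 | lithium (Z)-2-(methoxymethoxy)-1-(2,4,6-trifluorophenyl)ethen-1-olate (formed in the flask) | [Li]O/C(=C\OCOC)c1c(F)cc(F)cc1F | intermediate
23 | 2-(methoxymethoxy)-1-Chr-3-(2,4,6-trifluorophenyl)propane-1,3-dione (present as its lithium enolate, formed in the flask) | COCOC(C(=O)c1c(F)cc(F)cc1F)C(=O)c1cc(OCOC)c2OC(C)(C)CCc2c1CC=C(C)C | intermediate
24 | 5,7-difluoro-3-(methoxymethoxy)-2-Chr-4H-chromen-4-one | COCOc1c(-c2cc(OCOC)c3OC(C)(C)CCc3c2CC=C(C)C)oc2cc(F)cc(F)c2c1=O | intermediate
25 | 7-fluoro-3-(methoxymethoxy)-2-Chr-5-[2-(trimethylsilyl)ethoxy]-4H-chromen-4-one | COCOc1c(-c2cc(OCOC)c3OC(C)(C)CCc3c2CC=C(C)C)oc2cc(F)cc(OCC[Si](C)(C)C)c2c1=O | intermediate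
26 | 3-methylbut-2-en-1-ol (prenol) | CC(C)=CCO | starting material
27 | sodium 3-methylbut-2-en-1-olate (formed in the flask) | CC(C)=CC[O-].[Na+] | intermediate
28 | 3-(methoxymethoxy)-2-Chr-7-[(3-methylbut-2-en-1-yl)oxy]-5-[2-(trimethylsilyl)ethoxy]-4H-chromen-4-one | COCOc1c(-c2cc(OCOC)c3OC(C)(C)CCc3c2CC=C(C)C)oc2cc(OCC=C(C)C)cc(OCC[Si](C)(C)C)c2c1=O | intermediate
29 | 3-(methoxymethoxy)-2-Chr-8-(2-methylbut-3-en-2-yl)-5-[2-(trimethylsilyl)ethoxy]-8H-chromene-4,7-dione (racemic dienone, formed in the flask) | COCOC1=C(c2cc(OCOC)c3OC(C)(C)CCc3c2CC=C(C)C)OC2=C(C1=O)C(OCC[Si](C)(C)C)=CC(=O)C2C(C)(C)C=C | intermediate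
30 | 7-hydroxy-3-(methoxymethoxy)-2-Chr-8-(2-methylbut-3-en-2-yl)-5-[2-(trimethylsilyl)ethoxy]-4H-chromen-4-one | COCOc1c(-c2cc(OCOC)c3OC(C)(C)CCc3c2CC=C(C)C)oc2c(C(C)(C)C=C)c(O)cc(OCC[Si](C)(C)C)c2c1=O | intermediate
31 | 5,7-dihydroxy-3-(methoxymethoxy)-2-Chr-8-(2-methylbut-3-en-2-yl)-4H-chromen-4-one (formed in the flask) | COCOc1c(-c2cc(OCOC)c3OC(C)(C)CCc3c2CC=C(C)C)oc2c(C(C)(C)C=C)c(O)cc(O)c2c1=O | intermediate
32 | broussoflavonol E: 3,5,7-trihydroxy-2-[8-hydroxy-2,2-dimethyl-5-(3-methylbut-2-en-1-yl)chroman-6-yl]-8-(2-methylbut-3-en-2-yl)-4H-chromen-4-one | C=CC(C)(C)c1c(O)cc(O)c2c(=O)c(O)c(-c3cc(O)c4c(c3CC=C(C)C)CCC(C)(C)O4)oc12 | target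

## Step count and risks

Total step count: 17. Longest linear sequence: 14 steps (steps 4–17, from 6-bromovanillin).

**Step 16.** At 200 °C the [3,3] shift may be followed by abnormal Claisen isomerisation of the new side chain, ring closure of the freed phenol onto the vinyl group, loss of the prenyl group, or partial migration to C6. The fallback sets out from 28 and traps the phenol as it forms. Heating 28 in N,N-diethylaniline with acetic anhydride at 190 °C should give 7-acetoxy-3-(methoxymethoxy)-2-Chr-8-(2-methylbut-3-en-2-yl)-5-[2-(trimethylsilyl)ethoxy]-4H-chromen-4-one F1, in which the phenol is no longer available for the follow-up reactions. Methanolysis of the acetate with K2CO3 in MeOH at room temperature returns to the route at 30.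

**Step 14.** Chelation control may be incomplete, so that the alkoxide also attacks C7 or substitutes twice. The fallback sets out from 24 and reverses the order of the two ether-forming substitutions, so that selectivity rests on the para preference of a free alkoxide instead of on chelation. Potassium prenyloxide (prenol, KHMDS) with 18-crown-6 in DMSO/THF at room temperature should attack C7 and give 5-fluoro-3-(methoxymethoxy)-2-Chr-7-[(3-methylbut-2-en-1-yl)oxy]-4H-chromen-4-one F2. Sodium 2-(trimethylsilyl)ethoxide in THF at 40 °C then displaces the single remaining, carbonyl-flanked fluoride, and the route is rejoined at 28.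

**Step 13.** The tightly chelated lithium diketonate may close slowly, leaving time for intermolecular fluoride displacement by imidazolide or enolate, or part of the enolate may be O-acylated. The fallback sets out from ketone 6 and aldehyde 19 and builds the diketone at a lower oxidation level. Aldol addition of the lithium enolate of 6 to 19 (LiHMDS, THF, −78 °C, cold quench) should give 3-hydroxy-2-(methoxymethoxy)-3-Chr-1-(2,4,6-trifluorophenyl)propan-1-one F3 as a mixture of diastereomers. Dess–Martin oxidation gives diketone 23, now isolated, and K2CO3 in DMF at 60 °C effects the intramolecular fluoride displacement in the absence of other nucleophiles, returning to the route at 24.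

## Further compounds

F1 | step 16 | 7-acetoxy-3-(methoxymethoxy)-2-Chr-8-(2-methylbut-3-en-2-yl)-5-[2-(trimethylsilyl)ethoxy]-4H-chromen-4-one | COCOc1c(-c2cc(OCOC)c3OC(C)(C)CCc3c2CC=C(C)C)oc2c(C(C)(C)C=C)c(OC(C)=O)cc(OCC[Si](C)(C)C)c2c1=O
F2 | step 14 | 5-fluoro-3-(methoxymethoxy)-2-Chr-7-[(3-methylbut-2-en-1-yl)oxy]-4H-chromen-4-one | COCOc1c(-c2cc(OCOC)c3OC(C)(C)CCc3c2CC=C(C)C)oc2cc(OCC=C(C)C)cc(F)c2c1=O
F3 | step 13 | 3-hydroxy-2-(methoxymethoxy)-3-Chr-1-(2,4,6-trifluorophenyl)propan-1-one (mixture of diastereomers) | COCOC(C(O)c1cc(OCOC)c2OC(C)(C)CCc2c1CC=C(C)C)C(=O)c1c(F)cc(F)cc1F
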